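Remark on the chemistry: the target has no stereocentre, so the stereocentres of 4, 7, 10 and 12 are formed racemic and are all erased before the end of the route.

## Analysis of the target

Irisoquin C (15) is a single carbocycle, a 1,4-benzoquinone, with carbonyls at C1 and C4, a free hydroxyl at C2, an unbranched nonadecyl chain at C3, a methoxy group at C5 and the only ring hydrogen at C6. It has no stereocentre and no stereogenic double bond, so the whole problem is one of regiochemistry on the ring. The C2 hydroxyl and the C5 methoxy are both oxygens of vinylogous acid units (O–C2=C3–C4=O and O–C5=C6–C1=O). They differ only in their neighbour (chain or hydrogen) and in being free or methylated, and telling them apart is the central difficulty. The quinone is an oxidant and a Michael acceptor, the hydroxyquinone is acidic, and the methoxy group is a vinylogous ester that nucleophiles and aqueous base displace, so such conditions are excluded once the quinone exists. The C19 chain adds no reactivity but makes every intermediate waxy and poorly soluble in cold polar media. The strategy rests on the contiguous array C1–C2–C3–C4: the oxygen-bearing C2 and the chain-bearing C3 are the two alkene carbons of a squarate-derived cyclobutenedione, and C1 and C4 are its two carbonyl carbons. C6 and the methoxy-bearing C5 come from a 2-methoxyvinyl group attached at C1.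

## Retrosynthetic reasoning

15 to 14. The last disconnection is the O–alkyl bond at the C2 oxygen. Carrying that oxygen as the isopropyl ether 14 keeps it distinct from the C5 methyl ether throughout, and the isopropyl group is the ester group the squarate 3 already carries, so no separate protection step is spent. The forward reaction must remove a secondary alkyl group from one vinylogous ester while leaving the methyl group of the other untouched.

14 to 13. The quinone is taken back to hydroquinone 13, a change of oxidation level only. Hydroquinone 13 is the direct product of the ring-forming step and is air-sensitive, so the forward oxidation is deliberate and mild rather than an extra burden.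

13 to 10 (key disconnection). The ring bond C4–C5 is cut and the bond between C1 and C4 is re-formed, which folds the arene back through cyclohexadienone 12 and dienylketene 11 to the four-membered ring of cyclobutenone 10. This is the only carbon–carbon bond of the six-membered ring that is made during ring construction; every substituent is already in place in 10. What is gained is that the regiochemical problem of a pentasubstituted ring is reduced to the order of two additions to a cyclobutenedione. The forward reaction has to open the four-membered ring with the methoxyvinyl arm turned towards the ketene and close the six-membered ring on the methoxy-bearing vinyl carbon.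

10 to 5 and 9. The bond between the carbinol carbon (future C1) and the vinyl carbon (future C6) is cut, giving cyclobutenedione 5 and the vinyllithium 9. The cut is made here because the two carbonyls of 5 are electronically different. The carbonyl next to the chain-bearing carbon is a vinylogous ester and is deactivated, so the nucleophile must go to the carbonyl next to the isopropoxy-bearing carbon, which is exactly the connectivity 10 needs.

9 to 8, 7 and 6. The lithium reagent 9 comes from the cis-bromide 8 by halogen–lithium exchange with retention of geometry. Bromide 8 comes from dibromide 7 by loss of hydrogen bromide, and 7 from the enol ether 6 by halogen addition. The cis geometry matters for the reagent, not for the target, because only the cis-configured lithium species resists β-elimination.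

5 to 4, then 3 and 2; 2 to 1. The bond between C3 and the chain is cut last. Adduct 4 arises from addition of Grignard reagent 2 (from bromide 1) to one carbonyl of the symmetrical squarate 3, and acid-induced transposition of 4 with loss of one isopropoxy group gives 5. Introducing the chain first and the vinyl unit second is what fixes the chain next to the future C4 carbonyl.

## Alternatives that were turned down

Alternative 1: The ring is cut at C3–C4 and C5–C6, so that C4 and C5 with their oxygens come from diethyl oxalate A2 and C6, C1, C2, C3 and the chain come from tricosane-2,3-dione A1. In the forward key step the bis-enolate of A1 is acylated twice by A2 and the resulting cyclic tetraketone tautomerises to 2,5-dihydroxy-3-nonadecyl-1,4-benzoquinone A3. In its favour, the carbocycle, all four oxygens and the chain arrive in one operation from cheap reagents, and the step count to A3 is clearly lower than that of the chosen route; on step economy this alternative is stronger. Against it, A3 carries two free vinylogous-acid hydroxyls that differ only by their neighbour, so the final mono-methylation must favour the oxygen next to C6 over the one next to the chain and must stop before dimethylation, with nothing but a modest steric bias to rely on. In addition, A1 is not a stock compound, α-diketones self-condense under the alkoxide conditions, and the second acylation occurs at a methylene hindered by the long chain. The chosen route is longer, but the two oxygens are different from the first step (isopropyl against methyl), so no selectivity question is left for the end.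

Alternative 2: The ring is cut into three pieces. The alkenyl Fischer carbene of zerovalent chromium, pentacarbonyl[methoxy(1-methoxyethenyl)carbene]chromium A4, supplies C4, C5 and C6; the alkynylboronate 2-(henicos-1-yn-1-yl)-4,4,5,5-tetramethyl-1,3,2-dioxaborolane A5 supplies C2 and C3; one carbonyl ligand supplies C1. The forward key step is a Dötz-type benzannulation giving 4,5-dimethoxy-3-nonadecyl-2-(4,4,5,5-tetramethyl-1,3,2-dioxaborolan-2-yl)phenol A6, after which the carbon–boron bond is oxidised to the C2 hydroxyl and the para-methoxyphenol is oxidised to the quinone. In its favour, it is highly convergent, the boron marks the future C2 oxygen and so differentiates it from the C5 methoxy, and the step count is comparable to that of the chosen route; in convergence it is at least as strong. Against it stand a stoichiometric chromium carbonyl reagent, an electron-rich and sensitive carbene A4, and an alkyne partner A5 that needs a C21 terminal alkyne not held in stock. The end game is also delicate: A6 carries two methoxy groups, of which only the one at C4 may be lost, and peroxide oxidation of the carbon–boron bond next to a quinone or an electron-rich catechol risks ortho-quinone formation or epoxidation. The chosen route uses no stoichiometric heavy-metal complex in the ring-forming step and carries only one methoxy group, placed where it stays.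

Alternative 3: The ring bond C2–C3 is cut, leading back to an open tetraketide, methyl 3,5,7-trioxohexacosanoate A7. In the forward key step its C2 methylene condenses in an aldol reaction with its C7 ketone and dehydration gives the resorcylate methyl 2,4-dihydroxy-6-nonadecylbenzoate A8. In its favour are the biomimetic logic, inexpensive reagents, no cryogenic organometallic chemistry and a strong aromatisation driving force. On one point it is stronger than it first looks: the ester of A8 hydrogen-bonds its neighbouring hydroxyl, so the remote hydroxyl (the future C5 oxygen) can be methylated selectively. Against it, the ring is formed at the wrong oxidation level. Only the C1 and C5 oxygens are present; the ester carbon sits on the future C2 and must be exchanged for oxygen, for instance by reduction and a Dakin-type oxidation; and C4 needs a separate carbon–hydrogen oxidation. The cyclisation of A7 also competes with Claisen-type closure and pyrone formation. The count comes out well above that of the chosen route, which delivers all four oxygens at the correct positions in the ring-forming step and removes no carbon afterwards.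

Key step: step 7

## Route

Step 1
Reactants: 1 1-bromononadecane
Product: 2 nonadecylmagnesium bromide
Conditions: Mg turnings, I2 (cat.), THF, reflux
Reagents that add atoms: magnesium, [Mg]
Why: Grignard formation by magnesium insertion into a primary alkyl bromide; slow addition of 1 keeps Wurtz coupling low and the saturated chain is inert.

Step 2
Reactants: 2 nonadecylmagnesium bromide; 3 diisopropyl squarate (3,4-diisopropoxycyclobut-3-ene-1,2-dione)
Product: 4 rac-4-hydroxy-2,3-diisopropoxy-4-nonadecylcyclobut-2-en-1-one
Conditions: THF, −78 to −40 °C (2 added to 3); aq. NH4Cl
Reagents that add atoms: none
Why: 1,2-Addition of a Grignard reagent to one of the two equivalent carbonyls of the squarate; the remaining carbonyl of the alkoxide is a vinylogous ester and is too deactivated for a second addition at low temperature. The new carbinol centre is racemic and is destroyed in step 3.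

Step 3
Reactants: 4 rac-4-hydroxy-2,3-diisopropoxy-4-nonadecylcyclobut-2-en-1-one
Product: 5 3-isopropoxy-4-nonadecylcyclobut-3-ene-1,2-dione
Conditions: conc. HCl (cat.), CH2Cl2, rt
Reagents that add atoms: water, O
Why: Acid-catalysed allylic transposition: the tertiary allylic alcohol ionises to an alkoxy-stabilised cyclobutenyl cation, water adds at the distal isopropoxy-bearing carbon and the hemiketal loses propan-2-ol. This leaves the chain and the remaining isopropoxy group on the alkene of the dione.

Step 4
Reactants: 6 methyl vinyl ether
Product: 7 rac-1,2-dibromo-1-methoxyethane
Conditions: Br2, CH2Cl2, −78 °C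
Reagents that add atoms: bromine, BrBr
Why: Electrophilic addition of bromine across the enol ether double bond; the gas 6 is condensed cold and the reactive α-bromo ether 7 is used crude.

Step 5
Reactants: 7 rac-1,2-dibromo-1-methoxyethane
Product: 8 (Z)-1-bromo-2-methoxyethene
Conditions: PhNEt2, 90–100 °C; distil under reduced pressure
Reagents that add atoms: none
Why: Amine-mediated dehydrobromination, in which the α-bromide leaves through the oxocarbenium ion and the β-proton is then removed. The cis arrangement of halogen and alkoxy group is the favoured geometry of 1-halo-2-alkoxyethenes, and fractional distillation should enrich it further.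

Step 6
Reactants: 8 (Z)-1-bromo-2-methoxyethene; 5 3-isopropoxy-4-nonadecylcyclobut-3-ene-1,2-dione
Product: 10 rac-4-hydroxy-3-isopropoxy-4-[(Z)-2-methoxyethenyl]-2-nonadecylcyclobut-2-en-1-one, via [(Z)-2-methoxyethenyl]lithium 9 (not isolated)
Conditions: t-BuLi (2 equiv), THF–Et2O, −78 °C; then 5, −78 °C; aq. NH4Cl
Reagents that add atoms: none
Why: Bromine–lithium exchange with retention of geometry gives the oxygen-chelated cis-vinyllithium 9, in which lithium and methoxy are syn and anti β-elimination is not possible. Reagent 9 adds 1,2 to the carbonyl next to the isopropoxy-bearing carbon, because the other carbonyl is a deactivated vinylogous ester. The carbinol centre is formed racemic and is erased in step 7.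

Step 7
Reactants: 10 rac-4-hydroxy-3-isopropoxy-4-[(Z)-2-methoxyethenyl]-2-nonadecylcyclobut-2-en-1-one
Product: 13 2-isopropoxy-5-methoxy-3-nonadecylbenzene-1,4-diol, via dienylketene 11 (not isolated), via cyclohexadienone tautomer 12 (not isolated)
Conditions: toluene (degassed, 0.02 M), 110 °C, Ar
Reagents that add atoms: none
Why: Heating opens the cyclobutenone by a conrotatory 4π electrocyclic reaction that breaks the bond between the carbonyl carbon and the carbinol carbon and gives dienylketene 11; the hydroxyl, as the donor substituent, rotates outward, which places the methoxyvinyl arm cis to the ketene. The ketene carbon (future C4) then bonds to the methoxy-bearing vinyl terminus (future C5) in a thermal 6π electrocyclisation, the mode by which the six-membered carbocycle is closed, to give cyclohexadienone 12. Transfer of the hydrogen on the sp3 carbon of 12 to oxygen aromatises the ring to hydroquinone 13, and this gain of aromaticity drives the sequence. The closest known reaction type is the thermal ring expansion of 4-alkenyl- and 4-aryl-4-hydroxycyclobutenones to hydroquinones (Moore-type rearrangement). No stereocentre is created in the product: the carbinol centre of 10, the alkene geometry and the sp3 centre of 12 are all erased. The step needs torquoselectivity, secured by the outward preference of the hydroxyl, and six- over five-membered closure, secured because lactone formation would require the hydroxyl to rotate inward. Regiochemistry is already fixed in 10, where the ketene-forming carbonyl is flanked by the chain-bearing carbon, so the chain ends between the new C4 oxygen and the isopropoxy carbon. Dilute, degassed and acid-free conditions keep ketene dimerisation, air oxidation and ionisation of the tertiary alcohol in check.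

Step 8
Reactants: 13 2-isopropoxy-5-methoxy-3-nonadecylbenzene-1,4-diol
Product: 14 2-isopropoxy-5-methoxy-3-nonadecylcyclohexa-2,5-diene-1,4-dione
Conditions: Ag2O, Na2SO4, Et2O, rt
Reagents that add atoms: none
Why: Two-electron oxidation of an electron-rich hydroquinone to the para-quinone; the neutral, non-aqueous conditions leave both alkoxy groups in place.

Step 9
Reactants: 14 2-isopropoxy-5-methoxy-3-nonadecylcyclohexa-2,5-diene-1,4-dione
Product: 15 irisoquin C (2-hydroxy-5-methoxy-3-nonadecylcyclohexa-2,5-diene-1,4-dione)
Conditions: BCl3 (1 M in CH2Cl2), CH2Cl2, −78 to 0 °C; H2O
Reagents that add atoms: none
Why: Lewis-acid dealkylation of a vinylogous ester: BCl3 chelates the C1 carbonyl and the C2 ether oxygen, and chloride removes the secondary isopropyl group, whose cleavage is ionisation-assisted, much faster than it attacks the methyl group at C5 at low temperature. Hydrolysis of the boron–oxygen bond on work-up frees the hydroxyquinone.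

## Compound list

1 | 1-bromononadecane | CCCCCCCCCCCCCCCCCCCBr | starting material
2 | nonadecylmagnesium bromide | CCCCCCCCCCCCCCCCCCC[Mg]Br | intermediate
3 | diisopropyl squarate (3,4-diisopropoxycyclobut-3-ene-1,2-dione) | CC(C)OC1=C(OC(C)C)C(=O)C1=O | starting material
4 | rac-4-hydroxy-2,3-diisopropoxy-4-nonadecylcyclobut-2-en-1-one | CCCCCCCCCCCCCCCCCCCC1(O)C(OC(C)C)=C(OC(C)C)C1=O | intermediate
5 | 3-isopropoxy-4-nonadecylcyclobut-3-ene-1,2-dione | CCCCCCCCCCCCCCCCCCCC1=C(OC(C)C)C(=O)C1=O | intermediate
6 | methyl vinyl ether | COC=C | starting material
7 | rac-1,2-dibromo-1-methoxyethane | COC(Br)CBr | intermediate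
8 | (Z)-1-bromo-2-methoxyethene | CO/C=C\Br | intermediate
9 | [(Z)-2-methoxyethenyl]lithium | CO/C=C\[Li] | intermediate (not isolated)
10 | rac-4-hydroxy-3-isopropoxy-4-[(Z)-2-methoxyethenyl]-2-nonadecylcyclobut-2-en-1-one | CCCCCCCCCCCCCCCCCCCC1=C(OC(C)C)C(O)(/C=C\OC)C1=O | intermediate
11 | (3Z,5Z)-4-hydroxy-3-isopropoxy-6-methoxy-2-nonadecylhexa-1,3,5-trien-1-one | CCCCCCCCCCCCCCCCCCCC(=C=O)/C(OC(C)C)=C(O)\C=C/OC | intermediate (not isolated)
12 | rac-4-hydroxy-3-isopropoxy-6-methoxy-2-nonadecylcyclohexa-2,4-dien-1-one | CCCCCCCCCCCCCCCCCCCC1=C(OC(C)C)C(O)=CC(OC)C1=O | intermediate (not isolated)
13 | 2-isopropoxy-5-methoxy-3-nonadecylbenzene-1,4-diol | CCCCCCCCCCCCCCCCCCCc1c(O)c(OC)cc(O)c1OC(C)C | intermediate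
14 | 2-isopropoxy-5-methoxy-3-nonadecylcyclohexa-2,5-diene-1,4-dione | CCCCCCCCCCCCCCCCCCCC1=C(OC(C)C)C(=O)C=C(OC)C1=O | intermediate
15 | irisoquin C (2-hydroxy-5-methoxy-3-nonadecylcyclohexa-2,5-diene-1,4-dione) | CCCCCCCCCCCCCCCCCCCC1=C(O)C(=O)C=C(OC)C1=O | target

## Step count and least certain steps

Total step count: 9. Longest linear sequence: 7 steps (1, 2, 3, 6, 7, 8, 9, from bromide 1); steps 4 and 5 form the short branch that supplies 8.

Step 7 (key step). The most likely failure is diversion of the ring-opened ketene before six-membered closure. Inward rotation of the hydroxyl followed by its addition to the ketene would give a five-membered lactone, and trace acid can ionise the tertiary allylic alcohol, which the enol ether assists, before the ring opens. Air oxidation of the electron-rich product during isolation is a lesser concern. The fallback masks the hydroxyl. It sets out from 10, which with TMSCl and Et3N in CH2Cl2 should give 3-isopropoxy-4-[(Z)-2-methoxyethenyl]-2-nonadecyl-4-(trimethylsilyloxy)cyclobut-2-en-1-one F1. Thermolysis of this silyl ether in toluene or xylene follows the same electrocyclic path, with lactonisation and ionisation blocked, to give 3-isopropoxy-6-methoxy-2-nonadecyl-4-(trimethylsilyloxy)phenol F2. Removal of the silyl group with K2CO3 in methanol returns the route at 13.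

Step 6. Two processes threaten it: deprotonation or elimination of the bromo enol ether competing with halogen–lithium exchange, and acid-triggered allylic transposition of the adduct during work-up and chromatography. The latter calls for a cold quench and silica deactivated with Et3N. The fallback avoids the methoxyvinyl reagent and introduces the methoxy group after the ring is built. It sets out from 5, to which commercial vinylmagnesium bromide should add at the same carbonyl to give rac-4-ethenyl-4-hydroxy-3-isopropoxy-2-nonadecylcyclobut-2-en-1-one F3. Thermal ring expansion as in step 7 gives 2-isopropoxy-3-nonadecylbenzene-1,4-diol F4, and Ag2O oxidation gives 2-isopropoxy-3-nonadecylcyclohexa-2,5-diene-1,4-dione F5. Oxidative addition of methanol (MeOH, ZnCl2, air, with Ag2O to re-oxidise any hydroquinone) is expected at the carbon β to the more electrophilic carbonyl, the one not deactivated by the isopropoxy group. That carbon is C5, so the sequence comes back to the route at 14.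

Step 9. The risk is loss of chemoselectivity on the quinone: competing demethylation of the C5 vinylogous ester, or addition of chloride to the quinone, if the isopropyl cleavage needs more forcing conditions than expected. The fallback changes the order so that the cleavage is done on an aryl isopropyl ether, the substrate class for which selectivity of BCl3 over methyl ethers is best established. It sets out from 13, which with BCl3 in CH2Cl2 at low temperature should give 5-methoxy-3-nonadecylbenzene-1,2,4-triol F6. Oxidation of this triol with Ag2O or air gives the hydroxy-para-quinone directly and comes back at 15.

Step 5. The risk is incomplete geometric control in the elimination. Only the cis-bromide gives a lithium reagent that survives; the other geometry loses lithium methoxide after exchange, and the isomers may not separate cleanly by distillation. The fallback erases and re-sets the geometry. It sets out from 8 of whatever geometric composition, which with NaNH2 in liquid ammonia followed by protonation should give methoxyethyne F7. Radical hydrostannation with Bu3SnH (AIBN cat., neat) adds tin and hydrogen anti under kinetic control to give tributyl[(Z)-2-methoxyethenyl]stannane F8. Tin–lithium exchange with n-BuLi in THF at −78 °C proceeds with retention and returns the route at 9.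

## Further compounds

F1 | step 7 | rac-3-isopropoxy-4-[(Z)-2-methoxyethenyl]-2-nonadecyl-4-(trimethylsilyloxy)cyclobut-2-en-1-one | CCCCCCCCCCCCCCCCCCCC1=C(OC(C)C)C(O[Si](C)(C)C)(/C=C\OC)C1=O
F2 | step 7 | 3-isopropoxy-6-methoxy-2-nonadecyl-4-(trimethylsilyloxy)phenol | CCCCCCCCCCCCCCCCCCCc1c(O)c(OC)cc(O[Si](C)(C)C)c1OC(C)C
F3 | step 6 | rac-4-ethenyl-4-hydroxy-3-isopropoxy-2-nonadecylcyclobut-2-en-1-one | CCCCCCCCCCCCCCCCCCCC1=C(OC(C)C)C(O)(C=C)C1=O
F4 | step 6 | 2-isopropoxy-3-nonadecylbenzene-1,4-diol | CCCCCCCCCCCCCCCCCCCc1c(O)ccc(O)c1OC(C)C
F5 | step 6 | 2-isopropoxy-3-nonadecylcyclohexa-2,5-diene-1,4-dione | CCCCCCCCCCCCCCCCCCCC1=C(OC(C)C)C(=O)C=CC1=O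
F6 | step 9 | 5-methoxy-3-nonadecylbenzene-1,2,4-triol | CCCCCCCCCCCCCCCCCCCc1c(O)c(OC)cc(O)c1O
F7 | step 5 | methoxyethyne | COC#C
F8 | step 5 | tributyl[(Z)-2-methoxyethenyl]stannane | CCCC[Sn](CCCC)(CCCC)/C=C\OC
A1 | alternative 1 | tricosane-2,3-dione | CC(=O)C(=O)CCCCCCCCCCCCCCCCCCCC
A2 | alternative 1 | diethyl oxalate | CCOC(=O)C(=O)OCC
A3 | alternative 1 | 2,5-dihydroxy-3-nonadecyl-1,4-benzoquinone | CCCCCCCCCCCCCCCCCCCC1=C(O)C(=O)C=C(O)C1=O
A4 | alternative 2 | pentacarbonyl[methoxy(1-methoxyethenyl)carbene]chromium | C=C(OC)C(OC)=[Cr](=C=O)(=C=O)(=C=O)(=C=O)=C=O
A5 | alternative 2 | 2-(henicos-1-yn-1-yl)-4,4,5,5-tetramethyl-1,3,2-dioxaborolane | CCCCCCCCCCCCCCCCCCCC#CB1OC(C)(C)C(C)(C)O1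
A6 | alternative 2 | 4,5-dimethoxy-3-nonadecyl-2-(4,4,5,5-tetramethyl-1,3,2-dioxaborolan-2-yl)phenol | CCCCCCCCCCCCCCCCCCCc1c(B2OC(C)(C)C(C)(C)O2)c(O)cc(OC)c1OC
A7 | alternative 3 | methyl 3,5,7-trioxohexacosanoate | CCCCCCCCCCCCCCCCCCCC(=O)CC(=O)CC(=O)CC(=O)OC
A8 | alternative 3 | methyl 2,4-dihydroxy-6-nonadecylbenzoate | CCCCCCCCCCCCCCCCCCCc1cc(O)cc(O)c1C(=O)OC
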